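**One step.** In a world of one step, E + D → J + D, [D] stays at its charge and the order in D is one. The first-order constant, minus the log of the unconverted share of E over time, would then stand still. But the blue flask gives 0.0972 h⁻¹ at 3.00 h and 0.0750 h⁻¹ at 20.0 h, which is lower, so you take D to be dying there.

| setting | blue | amber | flask |
|---|---|---|---|
| E | 35 mM | 35 mM | 35 mM |
| D | 15 µM | 15 µM | 15 µM |
| X | 2.7 µM | 5.4 µM | 2.7 µM |
| remark | the very flask that is asked about, followed so far | run made earlier |  |

blue run (percent of the E charged): time / h: J / % = 3.00: 25.3; 6.00: 42.0; 10.0: 56.7; 12.0: 63.1; 15.0: 69.5; 20.0: 77.7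

amber run (percent of the E charged): time / d: J / % = 0.417: 47.8; 0.833: 70.5; 1.25: 79.7; 1.67: 88.6; 2.00: 88.4; 2.50: 92.8

(each reading ± 1 percentage point)

- what was read earlier has a scatter of 1 percentage point, one standard deviation
- steps thought possible: E + D -> J + D; 2 D -> L; D + X -> Q
- no earlier run changes the charge of D; that part of a forecast is a guess

- apparent order in D when 5.0% of the E are converted (percent change of the rate of making J for one percent more D charged)

**Working D.** Define the working D, w, as the D charged minus the X charged, which assumes X takes D one for one: 12.3 µM in the blue flask, and 9.60 µM in the amber flask. Their ratio is 0.780. At about 10.0 h, the log term of amber over that of blue reads 0.777.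

**The rule.** With the charges of E and X held fixed and X taking its D at the start, if D is lost by pairing into L, conversion depends on the product of w and time. At equal conversion, [D] is then the same multiple of w, so the rate follows w, and the order in charged D is the charge over w: 1.22.

**Weak link.** A ratio at equal time mixes loss with charge, so you reforge it at equal conversion, where times go inversely with w. Blue stands at 69.5% after 15.0 h and amber at 70.5% after 19.99 h, a ratio of 0.750. The first reading comes later than the time of 5.0% conversion, near 0.528 h, so X's reacting by then stays assumed. You commit to 1.22.

The forecast gives 1.2: “X seems to remove D quickly and stoichiometrically”.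

**The flask.** The simulation gives 1.2.

    E + D → J + D, rate k1*[E]*[D]/(1 + ([E]/Km1) + ([E]/Ksi1)^2) (0.110 M, 28.0 mM, k = 6.60 L mol⁻¹ s⁻¹)
    2 D → L (k = 2.10 L mol⁻¹ s⁻¹)
    D + X → Q (k = 750 L mol⁻¹ s⁻¹)

The flask reaches 5.0% at 0.508 h, and the capture of D by X as charged has a time of 8.23 min, shorter than that. With twice the D charged, w becomes 27.3 µM, a factor of 2.22 on this flask's w. In the simulated run with that charge, the rate at 5.0% rises by a factor of 2.22.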